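**Retrosynthetic overview**
1. Target ⇐ 12‑O‑TBS removal ⇐ acetylation of the 2,3,9‑triol ⇐ cis‑dihydroxylation of a (2Z)‑alkene ⇐ ring‑closing metathesis at C2=C3, which closes the ten‑membered ring last.
2. γ‑Lactone (C17–C19, O7) ⇐ Seebach lactic‑acid dioxolanone enolate added to C8 of a C8/C9 1,2‑diketone (Felkin control from C7), then lactonisation and C9 reduction.
3. C8–C9 bond ⇐ boron aldol of a ring A aldehyde with a (Z)‑enone α‑PMB‑oxy ketone (C3–C8); C7 by 1,3‑anti reduction; 5,6‑epoxide by hydroxyl‑directed epoxidation.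
4. Ring A ⇐ (S)‑carvone: formylation/methylation (C1), enone epoxidation (O12), Criegee rearrangement (14‑OAc), methylenation, Pd/formate hydrogenolysis (C11), hydroboration (C9/C10).
5. Ring order: cyclohexane (from carvone) → γ‑lactone → ten‑membered carbocycle.

Assumption/convention: locants are those of the target's briarane skeleton (C1–C20; ring A = C1, C10–C14; C18 = methyl on C17, C19 = lactone C=O; β = face of ring A carrying the C15 methyl), and compounds 21 and 33 are taken as purchasable.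

This route is a paper design: no step has been run, and the stereochemical outcomes rest on the models named in each "Why" line.

**Step 1**
Reactants: 1 (S)-(+)-carvone
Product: 2 6-(hydroxymethylidene)carvone
Conditions: NaH, HCO2Et, THF, 0 °C → rt; aq. HCl
Reagents that add atoms: ethyl formate, CCOC=O
Why: Crossed Claisen (formylation) at the only enolisable α′‑carbon (future C1) gives the stabilised hydroxymethylene ketone, the new carbon being C2; no stereocentre is set.

**Step 2**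
Reactants: 2 6-(hydroxymethylidene)carvone
Product: 3 quaternary keto aldehyde (15‑CH3 β, CHO α)
Conditions: MeI, K2CO3, acetone, rt
Reagents that add atoms: iodomethane, CI
Why: C‑Alkylation of the planar β‑dicarbonyl enolate, iodomethane approaching anti to the neighbouring isopropenyl group, sets the C1 quaternary centre (methyl trans, formyl cis to isopropenyl).

**Step 3**
Reactants: 3 quaternary keto aldehyde
Product: 4 dimethyl acetal of 3
Conditions: HC(OMe)3, PPTS (cat.), MeOH, rt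
Reagents that add atoms: trimethyl orthoformate, COC(OC)OC
Why: Acid‑catalysed acetalisation masks only the aldehyde, since the hindered conjugated ketone does not react.

**Step 4**
Reactants: 4 dimethyl acetal
Product: 5 11β,12β-epoxy ketone
Conditions: H2O2 (30%), NaOH (cat.), MeOH, 0 °C
Reagents that add atoms: hydrogen peroxide, OO
Why: Weitz–Scheffer nucleophilic epoxidation of the enone, hydroperoxide adding anti to the isopropenyl group as in carvone itself, places the C12 oxygen β.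

**Step 5**
Reactants: 5 11β,12β-epoxy ketone
Product: 7 14α-acetoxy epoxy ketone, via α-methoxy hydroperoxide 6 (not isolated)
Conditions: O3, NaHCO3, CH2Cl2/MeOH, −78 °C; then Ac2O, Et3N, DMAP (cat.), 0 °C → rt
Reagents that add atoms: ozone, [O-][O+]=O; methanol, CO
Why: Ozonolysis of the only alkene in methanol stops at the methoxy hydroperoxide, whose peracetate undergoes Criegee rearrangement with retention at the migrating C14, turning isopropenyl into the 14α‑acetate.

**Step 6**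
Reactants: 7 14α-acetoxy epoxy ketone
Product: 8 10-methylidene alkenyl oxirane
Conditions: Ph3PCH3Br, KOtBu, toluene, 0 °C → rt
Reagents that add atoms: methyltriphenylphosphonium bromide, C[P+](c1ccccc1)(c1ccccc1)c1ccccc1.[Br-]
Why: Wittig methylenation of the ketone (faster than attack on the acetate) introduces C9 and creates the alkenyl oxirane needed next.

**Step 7**
Reactants: 8 10-methylidene alkenyl oxirane
Product: 9 12β-hydroxy-11β-methyl-10-methylidene compound
Conditions: Pd2(dba)3·CHCl3 (cat.), n-Bu3P, HCO2H, Et3N, dioxane, rt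
Reagents that add atoms: none
Why: Tsuji hydrogenolysis of an alkenyl oxirane: palladium ionises the allylic C11–O bond with inversion and formate‑derived hydride is delivered from the metal to the α‑face of the more substituted terminus, so H11 is α, C20 is β and the 12β‑hydroxyl is kept.

**Step 8**
Reactants: 9 12β-hydroxy-11β-methyl-10-methylidene compound
Product: 10 12-O-TBS ether
Conditions: TBSCl, imidazole, DMAP (cat.), DMF, 40 °C
Reagents that add atoms: tert-butyl(chloro)dimethylsilane, CC(C)(C)[Si](C)(C)Cl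
Why: Silylation of the only hydroxyl, using the chloride rather than a silyl triflate because triflates attack the dimethyl acetal.

**Step 9**
Reactants: 10 12-O-TBS ether
Product: 12 C9 primary alcohol, via B-alkyl-9-BBN 11 (not isolated)
Conditions: 9-BBN, THF, 60 °C; then H2O2, aq. NaOAc, 0 °C → rt
Reagents that add atoms: hydrogen peroxide, OO
Why: Anti‑Markovnikov hydroboration–oxidation of the exocyclic alkene, with syn addition from the α‑face (away from the flanking C15 and C20 methyls and the 12β‑silyl ether), makes H10 α and C9 β.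

**Step 10**
Reactants: 12 C9 primary alcohol
Product: 13 C9-hydroxy C2-aldehyde
Conditions: PPTS, acetone/H2O, 55 °C
Reagents that add atoms: water, O
Why: Mild acid hydrolysis of the dimethyl acetal, which the secondary TBS ether and the acetate tolerate.

**Step 11**
Reactants: 13 C9-hydroxy C2-aldehyde
Product: 14 1α-vinyl C9 alcohol
Conditions: Ph3PCH3Br, KOtBu (3 equiv), THF, −78 → 0 °C
Reagents that add atoms: methyltriphenylphosphonium bromide, C[P+](c1ccccc1)(c1ccccc1)c1ccccc1.[Br-]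
Why: Wittig methylenation of the neopentyl aldehyde (excess ylide covers the free hydroxyl) installs the C2 vinyl group for the later metathesis.

**Step 12**
Reactants: 14 1α-vinyl C9 alcohol
Product: 15 ring A aldehyde
Conditions: Dess–Martin periodinane, NaHCO3, CH2Cl2, 0 °C
Reagents that add atoms: none
Why: Buffered Dess–Martin oxidation gives the C9 aldehyde without epimerising C10.

**Step 13**
Reactants: 16 methyl propiolate; 17 allyl bromide
Product: 18 methyl hex-5-en-2-ynoate
Conditions: CuI (cat.), K2CO3, Bu4NI, MeCN, rt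
Reagents that add atoms: none
Why: Copper‑catalysed allylation of the terminal alkyne (copper acetylide displacing bromide) gives the skipped enyne C3–C7.

**Step 14**
Reactants: 18 methyl hex-5-en-2-ynoate
Product: 19 methyl (2Z)-3-methylhexa-2,5-dienoate
Conditions: Me2CuLi (MeLi, CuI), THF, −78 °C; MeOH, −78 °C; aq. NH4Cl
Reagents that add atoms: lithium dimethylcuprate, [Li+].C[Cu-]C
Why: Syn carbocupration of the ynoate and cold protonation give the (Z)‑trisubstituted alkene (C4 cis to C7) and add C16.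

**Step 15**
Reactants: 19 methyl (2Z)-3-methylhexa-2,5-dienoate
Product: 20 (2Z)-N-methoxy-N,3-dimethylhexa-2,5-dienamide
Conditions: MeNH(OMe)·HCl, i-PrMgCl, THF, −20 °C
Reagents that add atoms: N,O-dimethylhydroxylamine hydrochloride, CNOC.Cl
Why: Weinreb amidation through the magnesium amide leaves the Z alkene untouched.

**Step 16**
Reactants: 21 tributyl(iodomethyl)stannane; 22 4-methoxybenzyl alcohol
Product: 23 tributyl[(4-methoxybenzyloxy)methyl]stannane
Conditions: NaH, THF/DMF, 0 °C → rt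
Reagents that add atoms: none
Why: Williamson ether synthesis on the primary iodide.

**Step 17**
Reactants: 23 tributyl[(4-methoxybenzyloxy)methyl]stannane; 20 (2Z)-Weinreb amide
Product: 25 (3Z)-1-(4-methoxybenzyloxy)-4-methylhepta-3,6-dien-2-one, via (PMB-oxy)methyllithium 24 (not isolated)
Conditions: n-BuLi, THF, −78 °C; then 20, −78 °C; aq. NH4Cl
Reagents that add atoms: none
Why: Tin–lithium exchange gives the α‑alkoxymethyllithium (C8), which adds once to the Weinreb amide through its stable chelate to give the ketone.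

**Step 18**
Reactants: 25 (3Z)-α-PMB-oxy ketone; 15 ring A aldehyde
Product: 27 8,9-syn aldol, via (Z)-dibutylboron enolate 26 (not isolated)
Conditions: n-Bu2BOTf, i-Pr2NEt, CH2Cl2, −78 °C; add 15, −78 → −20 °C; pH 7 buffer, MeOH, H2O2
Reagents that add atoms: none
Why: Boron‑mediated syn aldol through a Zimmerman–Traxler chair, the (Z)‑enolate attacking the α‑branched aldehyde in the anti‑Felkin sense (its alkoxy group avoids a syn‑pentane clash with C1), forms C8–C9 and sets the C9 carbinol as in the target.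

**Step 19**
Reactants: 27 8,9-syn aldol
Product: 28 7,9-anti diol
Conditions: Me4NBH(OAc)3, MeCN/AcOH, −30 °C
Reagents that add atoms: none
Why: Evans–Saksena reduction, with intramolecular hydride delivery from the C9 alkoxyborohydride, gives the 7,9‑anti diol and so relays C9 to the C7 centre.

**Step 20**
Reactants: 28 7,9-anti diol
Product: 29 (5R,6S)-5,6-epoxy diol
Conditions: m-CPBA, NaHCO3, CH2Cl2, 0 °C
Reagents that add atoms: 3-chloroperbenzoic acid, OOC(=O)c1cccc(Cl)c1
Why: Hydroxyl‑directed (Henbest) epoxidation of the Z allylic alcohol, where A(1,3) strain enforces the threo epoxy alcohol (O6 syn to O7), while the trisubstituted allylic alkene far outpaces the two terminal vinyl groups.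

**Step 21**
Reactants: 29 (5R,6S)-5,6-epoxy diol
Product: 30 7-O-TES ether
Conditions: Et3SiCl, imidazole, CH2Cl2, −20 °C
Reagents that add atoms: chlorotriethylsilane, CC[Si](Cl)(CC)CC
Why: Silylation occurs at the less hindered C7 hydroxyl because the C9 hydroxyl is flanked by ring A.

**Step 22**
Reactants: 30 7-O-TES ether
Product: 31 8,9-diol
Conditions: DDQ, CH2Cl2/pH 7 buffer, 0 °C
Reagents that add atoms: none
Why: Oxidative cleavage of the PMB ether under buffered aqueous conditions leaves silyl ethers, acetate and epoxide intact.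

**Step 23**
Reactants: 31 8,9-diol
Product: 32 8,9-diketone
Conditions: IBX, DMSO, rt
Reagents that add atoms: none
Why: IBX oxidises the vicinal diol to the 1,2‑diketone without C–C cleavage, deliberately erasing the C8 and C9 relay centres.

**Step 24**
Reactants: 33 (2S,5S)-2-tert-butyl-5-methyl-1,3-dioxolan-4-one; 32 8,9-diketone
Product: 35 C8 carbinol adduct, via lithium enolate 34 (not isolated)
Conditions: LiN(i-Pr)2, THF, −78 °C; then 32, −78 °C; aq. NH4Cl
Reagents that add atoms: none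
Why: Seebach self‑regeneration of stereocentres: the enolate reacts on the face trans to tert‑butyl (C17 fixed) at the less hindered, more electrophilic C8 carbonyl under polar Felkin–Anh control by the 7‑silyloxy group, which sets C8.

**Step 25**
Reactants: 35 C8 carbinol adduct
Product: 37 γ-lactone 9-ketone, via 7-hydroxy dioxolanone 36 (not isolated)
Conditions: HF·pyridine, pyridine, THF, 0 °C → rt
Reagents that add atoms: none
Why: Buffered fluoride removes only the TES ether and the freed 7‑hydroxyl opens the activated dioxolanone (5‑exo‑trig transesterification) to the γ‑lactone with loss of pivalaldehyde, while C9 is still a ketone and cannot compete.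

**Step 26**
Reactants: 37 γ-lactone 9-ketone
Product: 38 9-alcohol seco-diene
Conditions: NaBH4, MeOH/CH2Cl2, −40 °C
Reagents that add atoms: none
Why: Ketone‑selective borohydride reduction under Felkin–Anh control (hydride anti to the C8 oxygen and to quaternary C1) gives the 9S alcohol.

**Step 27**
Reactants: 38 9-alcohol seco-diene
Product: 39 macrocyclic (2Z)-alkene
Conditions: second-generation Hoveyda–Grubbs catalyst [RuCl2(H2IMes)(=CH-C6H4-2-O-i-Pr)] (10 mol%), toluene (1 mM), 80 °C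
Reagents that add atoms: none
Why: Ring‑closing metathesis of the two monosubstituted alkenes closes the ten‑membered ring, which is expected to hold only the Z alkene.

**Step 28**
Reactants: 39 macrocyclic (2Z)-alkene
Product: 40 2,3-diol
Conditions: OsO4 (cat.), NMO, acetone/H2O, rt
Reagents that add atoms: osmium tetroxide (oxygen carrier), O=[Os](=O)(=O)=O; N-methylmorpholine N-oxide, C[N+]1([O-])CCOCC1; water, O
Why: Upjohn dihydroxylation, syn addition to the Z alkene from the outer face opposite the allylic ring bonds C1–C10 and C4–C5, gives the cis 2R,3S diol.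

**Step 29**
Reactants: 40 2,3-diol
Product: 41 12-O-TBS tetraacetate
Conditions: Ac2O, pyridine, DMAP (cat.), CH2Cl2, 0 °C → rt
Reagents that add atoms: acetic anhydride, CC(=O)OC(C)=O
Why: Acylation of the three secondary hydroxyls (C2, C3, C9), the tertiary C8 and C17 hydroxyls staying free under these conditions.

**Step 30**
Reactants: 41 12-O-TBS tetraacetate
Product: 42 target CNP0287149.1
Conditions: HF·pyridine, THF, rt
Reagents that add atoms: none
Why: Fluoride desilylation frees the 12β‑hydroxyl without touching acetates, lactone or epoxide.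

**Compound list**
1 | (S)-(+)-carvone, (5S)-2-methyl-5-(prop-1-en-2-yl)cyclohex-2-en-1-one | O=C1C(C)=CC[C@H](C(C)=C)C1 | starting material
2 | 6-(hydroxymethylidene)carvone (stereocentre of 1 unchanged) | O=C1C(C)=CC[C@H](C(C)=C)C1=CO | intermediate
3 | 1,3-dimethyl-2-oxo-6-(prop-1-en-2-yl)cyclohex-3-ene-1-carbaldehyde, CHO cis to isopropenyl (15-CH3 β, CHO α, 14-isopropenyl α) | O=C1C(C)=CC[C@H](C(C)=C)[C@]1(C)C=O | intermediate
4 | dimethyl acetal of 3 | O=C1C(C)=CC[C@H](C(C)=C)[C@]1(C)C(OC)OC | intermediate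
5 | 11β,12β-epoxide of 4 (epoxide trans to isopropenyl) | O=C1[C@@]2(C)O[C@H]2C[C@H](C(C)=C)[C@]1(C)C(OC)OC | intermediate
6 | α-methoxy hydroperoxide from 5 (isopropenyl converted to C(CH3)(OCH3)OOH) | O=C1[C@@]2(C)O[C@H]2C[C@H](C(C)(OC)OO)[C@]1(C)C(OC)OC | intermediate
7 | 14α-acetoxy-11β,12β-epoxy C10 ketone, C2 dimethyl acetal | O=C1[C@@]2(C)O[C@H]2C[C@H](OC(C)=O)[C@]1(C)C(OC)OC | intermediate
8 | 10-methylidene analogue of 7 (alkenyl oxirane) | C=C1[C@@]2(C)O[C@H]2C[C@H](OC(C)=O)[C@]1(C)C(OC)OC | intermediate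
9 | 14α-acetoxy-12β-hydroxy-1β,11β-dimethyl-10-methylidene cyclohexane, C2 dimethyl acetal at 1α | C=C1[C@@H](C)[C@@H](O)C[C@H](OC(C)=O)[C@]1(C)C(OC)OC | intermediate
10 | 12-O-TBS ether of 9 | C=C1[C@@H](C)[C@@H](O[Si](C)(C)C(C)(C)C)C[C@H](OC(C)=O)[C@]1(C)C(OC)OC | intermediate
11 | B-(C9-alkyl)-9-borabicyclo[3.3.1]nonane from 10 (H10 α) | C(B1C2CCCC1CCC2)[C@H]1[C@@H](C)[C@@H](O[Si](C)(C)C(C)(C)C)C[C@H](OC(C)=O)[C@]1(C)C(OC)OC | intermediate
12 | 10β-hydroxymethyl compound (C9 alcohol), C2 dimethyl acetal | OC[C@H]1[C@@H](C)[C@@H](O[Si](C)(C)C(C)(C)C)C[C@H](OC(C)=O)[C@]1(C)C(OC)OC | intermediate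
13 | C9 alcohol, C2 aldehyde | OC[C@H]1[C@@H](C)[C@@H](O[Si](C)(C)C(C)(C)C)C[C@H](OC(C)=O)[C@]1(C)C=O | intermediate
14 | C9 alcohol, 1α-vinyl | OC[C@H]1[C@@H](C)[C@@H](O[Si](C)(C)C(C)(C)C)C[C@H](OC(C)=O)[C@]1(C)C=C | intermediate
15 | ring A aldehyde: 14α-acetoxy-12β-(TBS-oxy)-1β,11β-dimethyl-1α-vinylcyclohexane-10β-carbaldehyde | O=C[C@H]1[C@@H](C)[C@@H](O[Si](C)(C)C(C)(C)C)C[C@H](OC(C)=O)[C@]1(C)C=C | intermediate
16 | methyl propiolate | C#CC(=O)OC | starting material
17 | allyl bromide | C=CCBr | starting material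
18 | methyl hex-5-en-2-ynoate | C=CCC#CC(=O)OC | intermediate
19 | methyl (2Z)-3-methylhexa-2,5-dienoate | C=CC/C(C)=C\C(=O)OC | intermediate
20 | (2Z)-N-methoxy-N,3-dimethylhexa-2,5-dienamide | C=CC/C(C)=C\C(=O)N(C)OC | intermediate
21 | tributyl(iodomethyl)stannane | CCCC[Sn](CCCC)(CCCC)CI | starting material
22 | 4-methoxybenzyl alcohol | COc1ccc(CO)cc1 | starting material
23 | tributyl[(4-methoxybenzyloxy)methyl]stannane | CCCC[Sn](CCCC)(CCCC)COCc1ccc(OC)cc1 | intermediate
24 | [(4-methoxybenzyloxy)methyl]lithium | [Li]COCc1ccc(OC)cc1 | intermediate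
25 | (3Z)-1-(4-methoxybenzyloxy)-4-methylhepta-3,6-dien-2-one (C3–C8 fragment) | C=CC/C(C)=C\C(=O)COCc1ccc(OC)cc1 | intermediate
26 | (Z)-di-n-butylboron enolate of 25 (O–B cis to OPMB) | C=CC/C(C)=C\C(OB(CCCC)CCCC)=C\OCc1ccc(OC)cc1 | intermediate
27 | aldol: C7 ketone, 8-OPMB, 9-OH, 8,9-syn, C9 as in target | C=CC/C(C)=C\C(=O)[C@H](OCc1ccc(OC)cc1)[C@@H](O)[C@H]1[C@@H](C)[C@@H](O[Si](C)(C)C(C)(C)C)C[C@H](OC(C)=O)[C@]1(C)C=C | intermediate
28 | 7,9-anti diol, 8-OPMB, C7 as in target | C=CC/C(C)=C\[C@H](O)[C@H](OCc1ccc(OC)cc1)[C@@H](O)[C@H]1[C@@H](C)[C@@H](O[Si](C)(C)C(C)(C)C)C[C@H](OC(C)=O)[C@]1(C)C=C | intermediate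
29 | (5R,6S)-5,6-epoxy 7,9-diol, 8-OPMB | C=CC[C@@]2(C)O[C@H]2[C@H](O)[C@H](OCc1ccc(OC)cc1)[C@@H](O)[C@H]1[C@@H](C)[C@@H](O[Si](C)(C)C(C)(C)C)C[C@H](OC(C)=O)[C@]1(C)C=C | intermediate
30 | 7-O-TES ether of 29 | C=CC[C@@]2(C)O[C@H]2[C@H](O[Si](CC)(CC)CC)[C@H](OCc1ccc(OC)cc1)[C@@H](O)[C@H]1[C@@H](C)[C@@H](O[Si](C)(C)C(C)(C)C)C[C@H](OC(C)=O)[C@]1(C)C=C | intermediate
31 | 8,9-diol, 7-OTES | C=CC[C@@]2(C)O[C@H]2[C@H](O[Si](CC)(CC)CC)[C@H](O)[C@@H](O)[C@H]1[C@@H](C)[C@@H](O[Si](C)(C)C(C)(C)C)C[C@H](OC(C)=O)[C@]1(C)C=C | intermediate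
32 | 8,9-diketone, 7-OTES | C=CC[C@@]2(C)O[C@H]2[C@H](O[Si](CC)(CC)CC)C(=O)C(=O)[C@H]1[C@@H](C)[C@@H](O[Si](C)(C)C(C)(C)C)C[C@H](OC(C)=O)[C@]1(C)C=C | intermediate
33 | (2S,5S)-2-tert-butyl-5-methyl-1,3-dioxolan-4-one (cis) | C[C@@H]1O[C@H](C(C)(C)C)OC1=O | starting material
34 | lithium enolate of 33 | CC1=C([O-])O[C@@H](C(C)(C)C)O1.[Li+] | intermediate
35 | C8 tertiary carbinol carrying the dioxolanone (C17), 9-ketone, 7-OTES | C=CC[C@@]2(C)O[C@H]2[C@H](O[Si](CC)(CC)CC)[C@](O)([C@@]3(C)O[C@H](C(C)(C)C)OC3=O)C(=O)[C@H]1[C@@H](C)[C@@H](O[Si](C)(C)C(C)(C)C)C[C@H](OC(C)=O)[C@]1(C)C=C | intermediate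
36 | 7-hydroxy analogue of 35 | C=CC[C@@]2(C)O[C@H]2[C@H](O)[C@](O)([C@@]3(C)O[C@H](C(C)(C)C)OC3=O)C(=O)[C@H]1[C@@H](C)[C@@H](O[Si](C)(C)C(C)(C)C)C[C@H](OC(C)=O)[C@]1(C)C=C | intermediate
37 | 8,17-dihydroxy γ-lactone (C19 to O7), 9-ketone | C=CC[C@@]3(C)O[C@H]3[C@@H]2OC(=O)[C@](C)(O)[C@]2(O)C(=O)[C@H]1[C@@H](C)[C@@H](O[Si](C)(C)C(C)(C)C)C[C@H](OC(C)=O)[C@]1(C)C=C | intermediate
38 | 9-alcohol of 37 (seco-diene) | C=CC[C@@]3(C)O[C@H]3[C@@H]2OC(=O)[C@](C)(O)[C@]2(O)[C@@H](O)[C@H]1[C@@H](C)[C@@H](O[Si](C)(C)C(C)(C)C)C[C@H](OC(C)=O)[C@]1(C)C=C | intermediate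
39 | ten-membered (2Z)-alkene (full briarane skeleton) | C1[C@@]2(C)O[C@H]2[C@@H]2OC(=O)[C@](C)(O)[C@]2(O)[C@@H](O)[C@H]2[C@@H](C)[C@@H](O[Si](C)(C)C(C)(C)C)C[C@H](OC(C)=O)[C@]2(C)/C=C\1 | intermediate
40 | 2,3-cis-diol, 14-OAc, 12-OTBS | O[C@H]1C[C@@]2(C)O[C@H]2[C@@H]2OC(=O)[C@](C)(O)[C@]2(O)[C@@H](O)[C@H]2[C@@H](C)[C@@H](O[Si](C)(C)C(C)(C)C)C[C@H](OC(C)=O)[C@]2(C)[C@H]1O | intermediate
41 | 12-O-TBS ether of the target | CC(=O)O[C@H]1C[C@@]2(C)O[C@H]2[C@@H]2OC(=O)[C@](C)(O)[C@]2(O)[C@@H](OC(C)=O)[C@H]2[C@@H](C)[C@@H](O[Si](C)(C)C(C)(C)C)C[C@H](OC(C)=O)[C@]2(C)[C@H]1OC(C)=O | intermediate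
42 | CNP0287149.1: (1R,2R,3S,5R,6S,7S,8S,9S,10S,11R,12S,14S,17R)-2,3,9,14-tetraacetoxy-5,6-epoxy-8,12,17-trihydroxybriarane 19,7-lactone | CC(=O)O[C@H]1C[C@@]2(C)O[C@H]2[C@@H]2OC(=O)[C@](C)(O)[C@]2(O)[C@@H](OC(C)=O)[C@H]2[C@@H](C)[C@@H](O)C[C@H](OC(C)=O)[C@]2(C)[C@H]1OC(C)=O | target

**Totals**
Total steps: 30. Longest linear sequence: 25 (steps 1–12 and 18–30); steps 13–17 make the side fragment 25.

**Three steps most likely to fail**

Step 18 (aldol). The anti‑Felkin face selectivity is a model prediction, and C9 relays the configuration of C7. The fallback sets out from 15 and 25 and comes back at 32. If the Felkin adduct dominates, it is the 8,9-bis-epimeric syn aldol F1, and it is carried on instead of discarded. A 1,3‑syn (Narasaka–Prasad) reduction with Et2BOMe and NaBH4 in THF/MeOH at −78 °C gives the 7,9-syn diol F2, which has the same C7 centre as 28. The same m‑CPBA epoxidation gives the epoxy diol F3, Et3SiCl/imidazole gives the 7-O-TES ether F4, and DDQ gives the 8,9-diol F5. IBX then erases C8 and C9 and delivers 32.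

Step 24 (Seebach addition). The basic enolate may instead deprotonate C7 or C10 of the diketone, or add with poor regio‑ or face selectivity. The fallback sets out from 32 and 33 and comes back at 35. Compound 33 is converted with LiN(i-Pr)2 and Me3SiCl into its silyl ketene acetal (2S)-2-tert-butyl-5-methyl-4-(trimethylsilyloxy)-1,3-dioxole F6. This neutral nucleophile is added to 32 in a Mukaiyama aldol promoted by ZnCl2 (or 5 M LiClO4 in Et2O), which cannot enolise the diketone. Aqueous work‑up hydrolyses the silyl aldolate to 35.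

Step 27 (ring‑closing metathesis). Ten‑membered ring closure may give dimers or stall at the hindered neopentyl vinyl group. The fallback sets out from 38 and comes back at 40. Ozonolysis of both terminal alkenes (O3, CH2Cl2, −78 °C; Me2S) gives the seco-2,3-dialdehyde F7, used at once because it is a β,γ‑epoxy aldehyde. Samarium diiodide (SmI2, THF, −78 °C, high dilution) then closes the ring by intramolecular pinacol coupling. This would give the cis‑2,3‑diol 40 directly, replacing both metathesis and dihydroxylation.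

**Further compounds**
F1 | step 18 | 8,9-bis-epimeric syn aldol (Felkin adduct) | C=CC/C(C)=C\C(=O)[C@@H](OCc1ccc(OC)cc1)[C@H](O)[C@H]1[C@@H](C)[C@@H](O[Si](C)(C)C(C)(C)C)C[C@H](OC(C)=O)[C@]1(C)C=C
F2 | step 18 | 7,9-syn diol (8,9-bis-epimer of 28) | C=CC/C(C)=C\[C@H](O)[C@@H](OCc1ccc(OC)cc1)[C@H](O)[C@H]1[C@@H](C)[C@@H](O[Si](C)(C)C(C)(C)C)C[C@H](OC(C)=O)[C@]1(C)C=C
F3 | step 18 | (5R,6S)-epoxy diol (8,9-bis-epimer of 29) | C=CC[C@@]2(C)O[C@H]2[C@H](O)[C@@H](OCc1ccc(OC)cc1)[C@H](O)[C@H]1[C@@H](C)[C@@H](O[Si](C)(C)C(C)(C)C)C[C@H](OC(C)=O)[C@]1(C)C=C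
F4 | step 18 | 7-O-TES ether (8,9-bis-epimer of 30) | C=CC[C@@]2(C)O[C@H]2[C@H](O[Si](CC)(CC)CC)[C@@H](OCc1ccc(OC)cc1)[C@H](O)[C@H]1[C@@H](C)[C@@H](O[Si](C)(C)C(C)(C)C)C[C@H](OC(C)=O)[C@]1(C)C=C
F5 | step 18 | 8,9-diol (8,9-bis-epimer of 31) | C=CC[C@@]2(C)O[C@H]2[C@H](O[Si](CC)(CC)CC)[C@@H](O)[C@H](O)[C@H]1[C@@H](C)[C@@H](O[Si](C)(C)C(C)(C)C)C[C@H](OC(C)=O)[C@]1(C)C=C
F6 | step 24 | (2S)-2-tert-butyl-5-methyl-4-(trimethylsilyloxy)-1,3-dioxole | CC1=C(O[Si](C)(C)C)O[C@@H](C(C)(C)C)O1
F7 | step 27 | seco-2,3-dialdehyde from 38 | O=CC[C@@]3(C)O[C@H]3[C@@H]2OC(=O)[C@](C)(O)[C@]2(O)[C@@H](O)[C@H]1[C@@H](C)[C@@H](O[Si](C)(C)C(C)(C)C)C[C@H](OC(C)=O)[C@]1(C)C=O
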